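**Retrosynthetic overview**

- Target 16 ⇐ ethyl ester 14 (saponification) ⇐ cyclohexenone ester 12 (removal of two hydrogens with CuBr2); ring A becomes aromatic only at this late stage.
- 12 ⇐ ethyl acetoacetate 9 + (E)-enal 8: Michael bond ring C1–C6, then aldol bond ring C3–C4. Ring A is the only ring built.
- Feature: in the 1,2,3-trisubstituted ring A, the carboxyl carbon with ring C1, the oxygen-bearing C2 and C3 form the four-carbon acetoacetate unit. C4, C5 and the chain-bearing C6 are the carbonyl, α and β carbons of an enal.
- 8 ⇐ 13-phenyltridecanal 6 (Wittig with ylide 7) ⇐ bromide 3 (Grignard, DMF) ⇐ PhMgBr 1 + dibromide 2 (Li2CuCl4-catalysed coupling).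

Key step: step 4

Remark on the chemistry: the target is achiral. Compound 12 is drawn as the racemic trans keto tautomer; its configuration and keto/enol ratio are immaterial because both sp3 centres are erased in step 5.

**Step 1**
Reactants: 1 phenylmagnesium bromide; 2 1,12-dibromododecane
Product: 3 (12-bromododecyl)benzene
Conditions: 2 (3 equiv), Li2CuCl4 (3 mol %), THF, slow addition of 1, −10 → 0 °C; excess 2 recovered by distillation
Reagents that add atoms: none
Why: Kochi-type copper-catalysed coupling of a Grignard reagent with a primary alkyl bromide should form the aryl–C(sp3) bond, and the threefold excess of the symmetrical dibromide keeps double arylation low; no stereocentre is formed.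

**Step 2**
Reactants: 3 (12-bromododecyl)benzene
Product: 6 13-phenyltridecanal, via (12-phenyldodecyl)magnesium bromide 4 (not isolated), via bromomagnesium hemiaminalate 5 (not isolated)
Conditions: Mg turnings, I2 (cat.), THF, reflux; then DMF (3 equiv), 0 °C → rt; 1 M HCl
Reagents that add atoms: N,N-dimethylformamide, CN(C)C=O
Why: Bouveault aldehyde synthesis: the primary Grignard reagent adds once to DMF, and the tetrahedral magnesium hemiaminalate survives until acidic work-up, so the aldehyde is released only after all organometallic is quenched; no stereocentre is formed.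

**Step 3**
Reactants: 6 13-phenyltridecanal; 7 (triphenylphosphoranylidene)acetaldehyde
Product: 8 (E)-15-phenylpentadec-2-enal
Conditions: 7 (1.1 equiv), toluene, 80 °C
Reagents that add atoms: none
Why: Wittig olefination with a carbonyl-stabilised ylide should give the E-alkene under thermodynamic control of the oxaphosphetane, and the saturated aldehyde 6 is more electrophilic than the conjugated product, which limits a second homologation.

**Step 4**
Reactants: 8 (E)-15-phenylpentadec-2-enal; 9 ethyl acetoacetate
Product: 12 ethyl trans-2-oxo-6-(12-phenyldodecyl)cyclohex-3-ene-1-carboxylate (racemic), via Michael adduct keto aldehyde 10 (not isolated), via aldol hydroxy ketone 11 (not isolated)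
Conditions: 9 (1.5 equiv), NaOEt (0.2 equiv), EtOH/THF, slow addition of 8, 0 °C → rt; then HCl/EtOH, 0 °C → rt
Reagents that add atoms: none
Why: Ethoxide forms the doubly stabilised enolate of 9, which adds through its central carbon to the β-carbon of 8 (Michael addition, ring bond C1–C6) to give 10; the methyl-ketone enolate of 10 then attacks the freed aldehyde (aldol, ring bond C3–C4) to give 11, and acid-promoted loss of water gives the conjugated enone 12. The closest known reaction type is the alkoxide-mediated Michael–aldol (Robinson-type) annulation of acetoacetic esters with 2-alkenals to 6-alkyl-2-oxocyclohex-3-enecarboxylates. Ring A closes as a carbocycle in a 6-(enolendo)-exo-trig aldol, which is favoured, whereas closure from the acetoacetate central carbon would give a four-membered ring and closure through enol oxygen gives only a reversible hemiacetal. The stereocentre at C6 arises without control in the Michael step and C1 equilibrates through the enol to the trans isomer; both are racemic and are deleted in step 5, so no control is required. The step needs 1,4- over 1,2-addition and single over double Michael addition: the soft stabilised carbanion adds conjugately, 1,2-aldol adducts revert, and slow addition of 8 to excess 9 with catalytic base lets the intramolecular aldol consume 10 before it can add to a second enal. The saturated chain and the terminal phenyl ring are inert.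

**Step 5**
Reactants: 12 ethyl trans-2-oxo-6-(12-phenyldodecyl)cyclohex-3-ene-1-carboxylate (racemic)
Product: 14 ethyl 2-hydroxy-6-(12-phenyldodecyl)benzoate, via 1-bromo keto ester 13 (not isolated)
Conditions: CuBr2 (2.05 equiv), LiBr (1 equiv), MeCN, reflux
Reagents that add atoms: none
Why: Bromination–dehydrobromination aromatisation of a cyclohexenone: CuBr2 α-brominates the enolised β-keto ester at C1, the tertiary bromide 13 loses HBr across C1–C6 and the ring enolises to the phenol, driven by aromaticity, while this mild bromine source should leave the chain and the terminal phenyl ring untouched.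

**Step 6**
Reactants: 14 ethyl 2-hydroxy-6-(12-phenyldodecyl)benzoate
Product: 16 2-hydroxy-6-(12-phenyldodecyl)benzoic acid, via dipotassium salt 15 (not isolated)
Conditions: KOH (10 equiv), DMSO/H2O (4:1), 90 °C; then 2 M HCl, 0 °C
Reagents that add atoms: potassium hydroxide, [K+].[OH-]
Why: Saponification (BAc2 ester hydrolysis) of a di-ortho-substituted benzoate is slow, so poorly solvated hydroxide in aqueous DMSO at 90 °C is used; the salt 15 is stable to base and cold acidification should release the acid without decarboxylation.

**Compound list**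

1 | phenylmagnesium bromide | Br[Mg]c1ccccc1 | starting material
2 | 1,12-dibromododecane | BrCCCCCCCCCCCCBr | starting material
3 | (12-bromododecyl)benzene | BrCCCCCCCCCCCCc1ccccc1 | intermediate
4 | (12-phenyldodecyl)magnesium bromide (not isolated) | Br[Mg]CCCCCCCCCCCCc1ccccc1 | intermediate
5 | bromomagnesium 1-(dimethylamino)-13-phenyltridecan-1-olate (hemiaminalate, racemic, not isolated) | CN(C)C(O[Mg]Br)CCCCCCCCCCCCc1ccccc1 | intermediate
6 | 13-phenyltridecanal | O=CCCCCCCCCCCCCc1ccccc1 | intermediate
7 | (triphenylphosphoranylidene)acetaldehyde | O=CC=P(c1ccccc1)(c1ccccc1)c1ccccc1 | starting material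
8 | (E)-15-phenylpentadec-2-enal | O=C/C=C/CCCCCCCCCCCCc1ccccc1 | intermediate
9 | ethyl acetoacetate | CCOC(=O)CC(C)=O | starting material
10 | ethyl 2-acetyl-5-oxo-3-(12-phenyldodecyl)pentanoate (racemic mixture of diastereomers, not isolated) | CCOC(=O)C(C(C)=O)C(CC=O)CCCCCCCCCCCCc1ccccc1 | intermediate
11 | ethyl 4-hydroxy-2-oxo-6-(12-phenyldodecyl)cyclohexane-1-carboxylate (racemic mixture of diastereomers, not isolated) | CCOC(=O)C1C(=O)CC(O)CC1CCCCCCCCCCCCc1ccccc1 | intermediate
12 | ethyl trans-2-oxo-6-(12-phenyldodecyl)cyclohex-3-ene-1-carboxylate (racemic; one enantiomer drawn) | CCOC(=O)[C@@H]1C(=O)C=CC[C@H]1CCCCCCCCCCCCc1ccccc1 | intermediate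
13 | ethyl 1-bromo-2-oxo-6-(12-phenyldodecyl)cyclohex-3-ene-1-carboxylate (racemic, configuration at C1 not defined, not isolated) | CCOC(=O)C1(Br)C(=O)C=CCC1CCCCCCCCCCCCc1ccccc1 | intermediate
14 | ethyl 2-hydroxy-6-(12-phenyldodecyl)benzoate | CCOC(=O)c1c(O)cccc1CCCCCCCCCCCCc1ccccc1 | intermediate
15 | dipotassium 2-oxido-6-(12-phenyldodecyl)benzoate (not isolated) | [K+].[K+].[O-]C(=O)c1c([O-])cccc1CCCCCCCCCCCCc1ccccc1 | intermediate
16 | 2-hydroxy-6-(12-phenyldodecyl)benzoic acid | O=C(O)c1c(O)cccc1CCCCCCCCCCCCc1ccccc1 | target

**Step count**

Total steps: 6. Longest linear sequence: 6 steps (2 → 3 → 6 → 8 → 12 → 14 → 16).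

**Steps most likely to fail**

Step 4 (key step). The conjugate addition may be outrun by 1,2-addition or Knoevenagel condensation at the aldehyde, by alkoxide-induced self-condensation of the γ-enolisable enal, or by a second Michael addition, so that ring A does not close cleanly. The fallback leaves the annulation and attaches the chain to a ready-made salicylate ring by known cross-coupling; it sets out from bromide 3 and comes back at the salt 15. Commercial 5-hydroxy-2,2-dimethyl-4H-1,3-benzodioxin-4-one is triflated (Tf2O, pyridine, CH2Cl2, 0 °C) to 2,2-dimethyl-4-oxo-4H-1,3-benzodioxin-5-yl trifluoromethanesulfonate F1. Bromide 3 is converted with Zn dust (I2 cat., DMA, 80 °C) into (12-phenyldodecyl)zinc bromide F2. Negishi coupling of F1 with F2 (Pd(dppf)Cl2 cat., THF/DMA, 60 °C) should give 2,2-dimethyl-5-(12-phenyldodecyl)-4H-1,3-benzodioxin-4-one F3. KOH in DMSO/H2O at 60 °C opens the dioxinone to 15, and acidification as in step 6 gives 16.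

Step 5. The electron-rich salicylate ring may be brominated further once it forms, or loss of HBr may stall at the bromo keto ester. The fallback replaces halogenation by selenoxide syn-elimination; it sets out from 12 and comes back at 14. Selenenylation of the β-keto ester (PhSeCl, pyridine, CH2Cl2, 0 °C) should place selenium at C1 anti to the chain, hence syn to the C6 hydrogen, giving ethyl 2-oxo-1-(phenylselanyl)-6-(12-phenyldodecyl)cyclohex-3-ene-1-carboxylate F4. Oxidation (H2O2, CH2Cl2, 0 °C → rt) gives ethyl 2-oxo-1-(phenylseleninyl)-6-(12-phenyldodecyl)cyclohex-3-ene-1-carboxylate F5, which eliminates across C1–C6 and tautomerises to 14.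

Step 3. The stabilised ylide may react sluggishly with the aliphatic aldehyde, and the product enal may be olefinated a second time, giving over-homologated dienal. The fallback builds the enal by olefination at the ester oxidation level followed by redox adjustment; it sets out from 6 and comes back at 8. Horner–Wadsworth–Emmons reaction (triethyl phosphonoacetate, NaH, THF, 0 °C → rt) should give ethyl (E)-15-phenylpentadec-2-enoate F6. Reduction (i-Bu2AlH, CH2Cl2, −78 °C) gives (E)-15-phenylpentadec-2-en-1-ol F7, and allylic oxidation (MnO2, CH2Cl2, rt) gives 8.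

**Further compounds**

F1 | step 4 | 2,2-dimethyl-4-oxo-4H-1,3-benzodioxin-5-yl trifluoromethanesulfonate | CC1(C)OC(=O)c2c(OS(=O)(=O)C(F)(F)F)cccc2O1
F2 | step 4 | (12-phenyldodecyl)zinc bromide | Br[Zn]CCCCCCCCCCCCc1ccccc1
F3 | step 4 | 2,2-dimethyl-5-(12-phenyldodecyl)-4H-1,3-benzodioxin-4-one | CC1(C)OC(=O)c2c(CCCCCCCCCCCCc3ccccc3)cccc2O1
F4 | step 5 | ethyl 2-oxo-1-(phenylselanyl)-6-(12-phenyldodecyl)cyclohex-3-ene-1-carboxylate | CCOC(=O)C1([Se]c2ccccc2)C(=O)C=CCC1CCCCCCCCCCCCc1ccccc1
F5 | step 5 | ethyl 2-oxo-1-(phenylseleninyl)-6-(12-phenyldodecyl)cyclohex-3-ene-1-carboxylate | CCOC(=O)C1([Se](=O)c2ccccc2)C(=O)C=CCC1CCCCCCCCCCCCc1ccccc1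
F6 | step 3 | ethyl (E)-15-phenylpentadec-2-enoate | CCOC(=O)/C=C/CCCCCCCCCCCCc1ccccc1
F7 | step 3 | (E)-15-phenylpentadec-2-en-1-ol | OC/C=C/CCCCCCCCCCCCc1ccccc1
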